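**Plan**
- Retrosynthesis: the benzyl ethers and the stilbene C=C are cut first (debenzylation, Horner–Wadsworth–Emmons). The benzo ring is then read as a dehydrogenated cyclohexane-1,3-dione. The dihydrofuran ring O1–C2–C3–C3a–C7a is contracted to the cyclopropane C2–C3–C3a (O1–C2 cut, C2–C3a made). The cyclopropane is cut at C2–C3 and C3–C3a (benzylide plus arylidene dione) and the arylidene at C2=C3a (Knoevenagel).
- Enabling feature: C3a lies between the two oxygen-bearing ring carbons C4 and C7a, so it is the central carbon of a latent 1,3-dione (acceptor), and C2 carries a para-oxygenated aryl group (donor). C2–C3–C3a is therefore a spiro donor–acceptor cyclopropane that can ionise only at C2–C3a and is recaptured by the dione oxygen that becomes O1.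
- Forward order of rings: six-membered dione ring (bought), cyclopropane (step 3), dihydrofuran ring by ring expansion (step 4), benzo ring by dehydrogenation (step 5), then the stilbene arm (step 10) and the free phenols (step 11).
- Stereochemistry: C3 comes from the chiral sulfonium benzylide (reagent control) and is not touched again. C2 is set in the ring expansion under thermodynamic control, trans to the C3 aryl group, so both C2 epimers of the cyclopropane converge. The alkene is E from the phosphonate olefination.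

Key step: step 4

Remark: the facial sense of the benzylide from sulfide 1 toward an arylidene 1,3-dione has no direct precedent; it is assumed that the (1R,4R,5R) sulfide gives the sense needed here, and the enantiomeric sulfide would be used in the same way if it does not.

**Step 1**
Reactants: 1 (1R,4R,5R)-isothiocineole [(1R,4R,5R)-4,7,7-trimethyl-6-thiabicyclo[3.2.1]octane]; 2 3,5-bis(benzyloxy)benzyl bromide
Product: 3 (1R,4R,5R)-6-[3,5-bis(benzyloxy)benzyl]-4,7,7-trimethyl-6-thiabicyclo[3.2.1]octan-6-ium trifluoromethanesulfonate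
Conditions: LiOSO2CF3 (aq), CH2Cl2, rt
Reagents that add atoms: lithium trifluoromethanesulfonate, [Li+].[O-]S(=O)(=O)C(F)(F)F
Why: SN2 S-alkylation of the thioether by the benzylic bromide on its less hindered lone pair, with anion exchange to the non-nucleophilic triflate so that the alkylation cannot revert.

**Step 2**
Reactants: 4 ethyl 3,5-dioxocyclohexane-1-carboxylate; 5 4-(benzyloxy)-3-methoxybenzaldehyde
Product: 6 ethyl 4-{[4-(benzyloxy)-3-methoxyphenyl]methylidene}-3,5-dioxocyclohexane-1-carboxylate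
Conditions: piperidine (10 mol%), AcOH (10 mol%), 4 Å molecular sieves, CH2Cl2, 0 °C, 4 added slowly to 5 (1.5 equiv); used at once
Reagents that add atoms: none
Why: Knoevenagel condensation of the cyclic 1,3-dione with an electron-rich aryl aldehyde, whose push–pull conjugation and the excess of aldehyde should hold back a second Michael addition of the dione; no stereocentre that survives is formed.

**Step 3**
Reactants: 3 (1R,4R,5R)-6-[3,5-bis(benzyloxy)benzyl]-4,7,7-trimethyl-6-thiabicyclo[3.2.1]octan-6-ium trifluoromethanesulfonate; 6 ethyl 4-{[4-(benzyloxy)-3-methoxyphenyl]methylidene}-3,5-dioxocyclohexane-1-carboxylate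
Product: 8 ethyl (1S,2S)-1-[4-(benzyloxy)-3-methoxyphenyl]-2-[3,5-bis(benzyloxy)phenyl]-4,8-dioxospiro[2.5]octane-6-carboxylate, via sulfonium benzylide 7 (not isolated)
Conditions: K2CO3 (powdered, anhydrous), MeCN, 0 °C to rt; filtration through Et3N-deactivated silica
Reagents that add atoms: none
Why: Corey–Chaykovsky-type Michael-initiated ring closure in which the semi-stabilised benzylide adds to the exocyclic carbon of the doubly activated alkene and the dione enolate carbon then displaces the sulfide by 3-exo-tet SN2 with inversion; the chiral sulfide fixes the face of the ylide carbon, which becomes the cyclopropane carbon bearing the 3,5-bis(benzyloxy)phenyl group (later C3), whereas the configuration at the other aryl-bearing carbon (trans drawn) and at C6 is of no consequence.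

**Step 4**
Reactants: 8 ethyl (1S,2S)-1-[4-(benzyloxy)-3-methoxyphenyl]-2-[3,5-bis(benzyloxy)phenyl]-4,8-dioxospiro[2.5]octane-6-carboxylate
Product: 9 ethyl (2S,3S)-2-[4-(benzyloxy)-3-methoxyphenyl]-3-[3,5-bis(benzyloxy)phenyl]-4-oxo-2,3,4,5,6,7-hexahydro-1-benzofuran-6-carboxylate
Conditions: Sc(OSO2CF3)3 (10 mol%), CH2Cl2, 0 °C to rt
Reagents that add atoms: none
Why: The Lewis acid binds the 1,3-dione and heterolyses the cyclopropane bond between the spiro carbon and the carbon bearing the 4-benzyloxy-3-methoxyphenyl group, giving a scandium dione enolate and a para-alkoxybenzyl cation. The enolate oxygen captures this cation in a 5-exo-trig closure (the cationic π-system stays outside the new ring), so the three-membered ring C2–C3–C3a grows by C7a and O1; this is a Cloke–Wilson cyclopropyl ketone to dihydrofuran ring expansion, and the closest precedent is the acid-catalysed ring-opening cyclisation of 2-aryl cyclohexane-1,3-dione-2-spirocyclopropanes. C3 is not involved in any bond change and keeps the configuration set in step 3. C2 is formed from a planar cation and, because closure is reversible under the Lewis acid, should settle trans to the C3 aryl group (control by the C3 stereocentre), so cis and trans cyclopropanes converge on one product. The regiochemistry needed (O1 to C2, C3 on C3a) is secured by the substituents: only the para-oxygenated aryl group stabilises a benzylic cation, while the meta-oxygenated ring at C3 does not, so the C3–C3a bond stays intact. The other selectivities needed are oxygen over carbon recapture (carbon recapture only returns 8) and cyclisation over loss of the C3 proton, both favoured by the intramolecular five-membered closure in a non-basic medium.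

**Step 5**
Reactants: 9 ethyl (2S,3S)-2-[4-(benzyloxy)-3-methoxyphenyl]-3-[3,5-bis(benzyloxy)phenyl]-4-oxo-2,3,4,5,6,7-hexahydro-1-benzofuran-6-carboxylate
Product: 11 ethyl (2S,3S)-2-[4-(benzyloxy)-3-methoxyphenyl]-3-[3,5-bis(benzyloxy)phenyl]-4-hydroxy-2,3-dihydro-1-benzofuran-6-carboxylate, via α-phenylselanyl ketone 10 (not isolated)
Conditions: LiN(iPr)2, THF, −78 °C; PhSeCl; then H2O2 (30% aq), pyridine, CH2Cl2, 0 °C to rt
Reagents that add atoms: none
Why: Kinetic enolisation at C5 (the only sp3 α-carbon of the vinylogous ester ketone), selenenylation, selenoxide syn-elimination toward the C6 hydrogen and tautomerisation of the resulting dienone to the phenol, which removes the C6 stereocentre and leaves C2 and C3 untouched because no enolate can form at the dihydrofuran carbons.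

**Step 6**
Reactants: 11 ethyl (2S,3S)-2-[4-(benzyloxy)-3-methoxyphenyl]-3-[3,5-bis(benzyloxy)phenyl]-4-hydroxy-2,3-dihydro-1-benzofuran-6-carboxylate
Product: 12 ethyl (2S,3S)-4-(benzyloxy)-2-[4-(benzyloxy)-3-methoxyphenyl]-3-[3,5-bis(benzyloxy)phenyl]-2,3-dihydro-1-benzofuran-6-carboxylate
Conditions: BnBr, K2CO3, DMF, rt
Reagents that add atoms: benzyl bromide, BrCc1ccccc1
Why: Williamson O-benzylation of the phenol so that all five phenolic oxygens carry the same group for a single final deprotection.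

**Step 7**
Reactants: 12 ethyl (2S,3S)-4-(benzyloxy)-2-[4-(benzyloxy)-3-methoxyphenyl]-3-[3,5-bis(benzyloxy)phenyl]-2,3-dihydro-1-benzofuran-6-carboxylate
Product: 13 {(2S,3S)-4-(benzyloxy)-2-[4-(benzyloxy)-3-methoxyphenyl]-3-[3,5-bis(benzyloxy)phenyl]-2,3-dihydro-1-benzofuran-6-yl}methanol
Conditions: iBu2AlH (2.5 equiv), CH2Cl2, −78 to 0 °C; Rochelle salt work-up
Reagents that add atoms: none
Why: Hydride reduction of the aryl ester to the benzylic alcohol, to which benzyl ethers and the dihydrofuran are inert.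

**Step 8**
Reactants: 13 {(2S,3S)-4-(benzyloxy)-2-[4-(benzyloxy)-3-methoxyphenyl]-3-[3,5-bis(benzyloxy)phenyl]-2,3-dihydro-1-benzofuran-6-yl}methanol
Product: 14 (2S,3S)-4-(benzyloxy)-2-[4-(benzyloxy)-3-methoxyphenyl]-3-[3,5-bis(benzyloxy)phenyl]-2,3-dihydro-1-benzofuran-6-carbaldehyde
Conditions: MnO2 (activated, excess), CH2Cl2, rt
Reagents that add atoms: none
Why: Selective oxidation of a benzylic alcohol to the aldehyde without over-oxidation and without touching the benzylic C2 and C3 positions.

**Step 9**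
Reactants: 15 4-(benzyloxy)-3-methoxybenzyl alcohol
Product: 17 diethyl [4-(benzyloxy)-3-methoxybenzyl]phosphonate, via benzylic bromide 16 (not isolated)
Conditions: PBr3, CH2Cl2, 0 °C; concentrate; P(OEt)3, 130 °C
Reagents that add atoms: triethyl phosphite, CCOP(OCC)OCC
Why: Conversion of the alcohol to the bromide followed by Michaelis–Arbuzov reaction with the phosphite, the labile electron-rich bromide being used without isolation.

**Step 10**
Reactants: 14 (2S,3S)-4-(benzyloxy)-2-[4-(benzyloxy)-3-methoxyphenyl]-3-[3,5-bis(benzyloxy)phenyl]-2,3-dihydro-1-benzofuran-6-carbaldehyde; 17 diethyl [4-(benzyloxy)-3-methoxybenzyl]phosphonate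
Product: 18 (2S,3S)-4-(benzyloxy)-2-[4-(benzyloxy)-3-methoxyphenyl]-6-{(E)-2-[4-(benzyloxy)-3-methoxyphenyl]ethenyl}-3-[3,5-bis(benzyloxy)phenyl]-2,3-dihydro-1-benzofuran
Conditions: KOtBu, THF, 0 °C to rt
Reagents that add atoms: none
Why: Horner–Wadsworth–Emmons olefination of an aryl aldehyde with a benzylic phosphonate anion, which should give the E-stilbene through the thermodynamically favoured elimination.

**Step 11**
Reactants: 18 (2S,3S)-4-(benzyloxy)-2-[4-(benzyloxy)-3-methoxyphenyl]-6-{(E)-2-[4-(benzyloxy)-3-methoxyphenyl]ethenyl}-3-[3,5-bis(benzyloxy)phenyl]-2,3-dihydro-1-benzofuran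
Product: 19 bisisorhapontigenin B [(2S,3S)-3-(3,5-dihydroxyphenyl)-2-(4-hydroxy-3-methoxyphenyl)-6-[(E)-2-(4-hydroxy-3-methoxyphenyl)ethenyl]-2,3-dihydro-1-benzofuran-4-ol]
Conditions: BCl3 (excess), C6HMe5 (pentamethylbenzene), CH2Cl2, −78 °C; MeOH quench
Reagents that add atoms: none
Why: Lewis acid cleavage of the five aryl benzyl ethers with a non-basic cation scavenger, which at low temperature should spare the two methyl ethers, the E-alkene and the trans-dihydrobenzofuran (whose only acid-induced change, ring opening at C2, leads back to the trans isomer).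

**Compound list**
1 | (1R,4R,5R)-isothiocineole | C[C@@H]1CC[C@@H]2C[C@H]1SC2(C)C | starting material
2 | 3,5-bis(benzyloxy)benzyl bromide | BrCc1cc(OCc2ccccc2)cc(OCc2ccccc2)c1 | starting material
3 | (1R,4R,5R)-6-[3,5-bis(benzyloxy)benzyl]-4,7,7-trimethyl-6-thiabicyclo[3.2.1]octan-6-ium trifluoromethanesulfonate (one configuration at sulfur, not drawn) | C[C@@H]1CC[C@@H]2C[C@H]1[S+](Cc1cc(OCc3ccccc3)cc(OCc3ccccc3)c1)C2(C)C.[O-]S(=O)(=O)C(F)(F)F | intermediate
4 | ethyl 3,5-dioxocyclohexane-1-carboxylate | CCOC(=O)C1CC(=O)CC(=O)C1 | starting material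
5 | 4-(benzyloxy)-3-methoxybenzaldehyde | COc1cc(C=O)ccc1OCc1ccccc1 | starting material
6 | ethyl 4-{[4-(benzyloxy)-3-methoxyphenyl]methylidene}-3,5-dioxocyclohexane-1-carboxylate (racemic) | CCOC(=O)C1CC(=O)C(=Cc2ccc(OCc3ccccc3)c(OC)c2)C(=O)C1 | intermediate
7 | [3,5-bis(benzyloxy)phenyl][(1R,4R,5R)-4,7,7-trimethyl-6-thiabicyclo[3.2.1]octan-6-ium-6-yl]methanide (sulfonium benzylide, not isolated) | C[C@@H]1CC[C@@H]2C[C@H]1[S+]([CH-]c1cc(OCc3ccccc3)cc(OCc3ccccc3)c1)C2(C)C | intermediate
8 | ethyl (1S,2S)-1-[4-(benzyloxy)-3-methoxyphenyl]-2-[3,5-bis(benzyloxy)phenyl]-4,8-dioxospiro[2.5]octane-6-carboxylate (C6 epimers) | CCOC(=O)C1CC(=O)C2(C(=O)C1)[C@H](c1ccc(OCc3ccccc3)c(OC)c1)[C@H]2c1cc(OCc3ccccc3)cc(OCc3ccccc3)c1 | intermediate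
9 | ethyl (2S,3S)-2-[4-(benzyloxy)-3-methoxyphenyl]-3-[3,5-bis(benzyloxy)phenyl]-4-oxo-2,3,4,5,6,7-hexahydro-1-benzofuran-6-carboxylate (C6 epimers) | CCOC(=O)C1CC(=O)C2=C(C1)O[C@H](c1ccc(OCc3ccccc3)c(OC)c1)[C@H]2c1cc(OCc3ccccc3)cc(OCc3ccccc3)c1 | intermediate
10 | ethyl (2S,3S)-2-[4-(benzyloxy)-3-methoxyphenyl]-3-[3,5-bis(benzyloxy)phenyl]-4-oxo-5-(phenylselanyl)-2,3,4,5,6,7-hexahydro-1-benzofuran-6-carboxylate (not isolated) | CCOC(=O)C1C([Se]c3ccccc3)C(=O)C2=C(C1)O[C@H](c1ccc(OCc3ccccc3)c(OC)c1)[C@H]2c1cc(OCc3ccccc3)cc(OCc3ccccc3)c1 | intermediate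
11 | ethyl (2S,3S)-2-[4-(benzyloxy)-3-methoxyphenyl]-3-[3,5-bis(benzyloxy)phenyl]-4-hydroxy-2,3-dihydro-1-benzofuran-6-carboxylate | CCOC(=O)c1cc(O)c2c(c1)O[C@H](c1ccc(OCc3ccccc3)c(OC)c1)[C@H]2c1cc(OCc3ccccc3)cc(OCc3ccccc3)c1 | intermediate
12 | ethyl (2S,3S)-4-(benzyloxy)-2-[4-(benzyloxy)-3-methoxyphenyl]-3-[3,5-bis(benzyloxy)phenyl]-2,3-dihydro-1-benzofuran-6-carboxylate | CCOC(=O)c1cc(OCc3ccccc3)c2c(c1)O[C@H](c1ccc(OCc3ccccc3)c(OC)c1)[C@H]2c1cc(OCc3ccccc3)cc(OCc3ccccc3)c1 | intermediate
13 | {(2S,3S)-4-(benzyloxy)-2-[4-(benzyloxy)-3-methoxyphenyl]-3-[3,5-bis(benzyloxy)phenyl]-2,3-dihydro-1-benzofuran-6-yl}methanol | OCc1cc(OCc3ccccc3)c2c(c1)O[C@H](c1ccc(OCc3ccccc3)c(OC)c1)[C@H]2c1cc(OCc3ccccc3)cc(OCc3ccccc3)c1 | intermediate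
14 | (2S,3S)-4-(benzyloxy)-2-[4-(benzyloxy)-3-methoxyphenyl]-3-[3,5-bis(benzyloxy)phenyl]-2,3-dihydro-1-benzofuran-6-carbaldehyde | O=Cc1cc(OCc3ccccc3)c2c(c1)O[C@H](c1ccc(OCc3ccccc3)c(OC)c1)[C@H]2c1cc(OCc3ccccc3)cc(OCc3ccccc3)c1 | intermediate
15 | 4-(benzyloxy)-3-methoxybenzyl alcohol | COc1cc(CO)ccc1OCc1ccccc1 | starting material
16 | 4-(benzyloxy)-3-methoxybenzyl bromide (not isolated) | COc1cc(CBr)ccc1OCc1ccccc1 | intermediate
17 | diethyl [4-(benzyloxy)-3-methoxybenzyl]phosphonate | CCOP(=O)(Cc1ccc(OCc2ccccc2)c(OC)c1)OCC | intermediate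
18 | (2S,3S)-4-(benzyloxy)-2-[4-(benzyloxy)-3-methoxyphenyl]-6-{(E)-2-[4-(benzyloxy)-3-methoxyphenyl]ethenyl}-3-[3,5-bis(benzyloxy)phenyl]-2,3-dihydro-1-benzofuran | COc1cc(/C=C/c2cc(OCc4ccccc4)c3c(c2)O[C@H](c2ccc(OCc4ccccc4)c(OC)c2)[C@H]3c2cc(OCc4ccccc4)cc(OCc4ccccc4)c2)ccc1OCc1ccccc1 | intermediate
19 | bisisorhapontigenin B, (2S,3S)-3-(3,5-dihydroxyphenyl)-2-(4-hydroxy-3-methoxyphenyl)-6-[(E)-2-(4-hydroxy-3-methoxyphenyl)ethenyl]-2,3-dihydro-1-benzofuran-4-ol | COc1cc(/C=C/c2cc(O)c3c(c2)O[C@H](c2ccc(O)c(OC)c2)[C@H]3c2cc(O)cc(O)c2)ccc1O | target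

**Step count and risks**
Total: 11 steps. Longest linear sequence: 9 steps (steps 2, 3, 4, 5, 6, 7, 8, 10, 11 from 4 and 5).

Most likely to fail, in this order:

Step 3. The transfer of chirality may be poor if the conjugate addition of the benzylide becomes reversible, so that the two faces of the ylide carbon equilibrate before ring closure. The fallback secures the configuration by resolution instead of reagent control. It sets out from 2 and 6. Tetrahydrothiophene and 2 (acetone, rt) give 1-[3,5-bis(benzyloxy)benzyl]thiolan-1-ium bromide F1. F1, 6 and K2CO3 in MeCN give racemic trans ethyl 1-[4-(benzyloxy)-3-methoxyphenyl]-2-[3,5-bis(benzyloxy)phenyl]-4,8-dioxospiro[2.5]octane-6-carboxylate F2. Treatment of F2 as in step 4 gives racemic trans ethyl 2-[4-(benzyloxy)-3-methoxyphenyl]-3-[3,5-bis(benzyloxy)phenyl]-4-oxo-2,3,4,5,6,7-hexahydro-1-benzofuran-6-carboxylate F3. F3 is separated by preparative chromatography on a chiral stationary phase (cellulose tris(3,5-dimethylphenylcarbamate)); the (2S,3S) enantiomer is 9, where the route is rejoined.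

Step 2. The arylidene dione may be consumed by a second Michael addition of the dione, or may not survive isolation. The fallback replaces the free alkene by a stable precursor that releases it only when the ylide is present. It sets out from 4 and 5. Condensation with sodium 4-methylbenzenesulfinate in HCO2H/H2O at rt gives ethyl 4-{[4-(benzyloxy)-3-methoxyphenyl](4-methylbenzenesulfonyl)methyl}-3-hydroxy-5-oxocyclohex-3-ene-1-carboxylate F4, a crystalline sulfone. F4, salt 3 and K2CO3 (3.5 equiv) in MeCN are then combined, so that loss of sulfinate from the enolate of F4 forms 6 in low concentration beside ylide 7. The route is rejoined at 8.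

Step 5. Enolisation may occur at the wrong site, or electrophilic selenium species may attack the electron-rich rings or over-oxidise the new phenol. The fallback sets out from 9 and uses catalytic aerobic dehydrogenation instead of enolate chemistry: Pd(OCOCF3)2 (5 mol%), 2-(dimethylamino)pyridine (10 mol%), TsOH (20 mol%), O2 (1 atm), DMSO, 80 °C. A palladium enolate at C5 undergoes β-hydride elimination and the dienone tautomerises, which gives 11 directly with no new compound on the way.

**Further compounds**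
F1 | step 3 | 1-[3,5-bis(benzyloxy)benzyl]thiolan-1-ium bromide | [Br-].C(c1cc(OCc2ccccc2)cc(OCc2ccccc2)c1)[S+]1CCCC1
F2 | step 3 | racemic trans ethyl 1-[4-(benzyloxy)-3-methoxyphenyl]-2-[3,5-bis(benzyloxy)phenyl]-4,8-dioxospiro[2.5]octane-6-carboxylate, rac-(1S,2S) | CCOC(=O)C1CC(=O)C2(C(=O)C1)C(c1ccc(OCc3ccccc3)c(OC)c1)C2c1cc(OCc3ccccc3)cc(OCc3ccccc3)c1
F3 | step 3 | racemic trans ethyl 2-[4-(benzyloxy)-3-methoxyphenyl]-3-[3,5-bis(benzyloxy)phenyl]-4-oxo-2,3,4,5,6,7-hexahydro-1-benzofuran-6-carboxylate, rac-(2S,3S) | CCOC(=O)C1CC(=O)C2=C(C1)OC(c1ccc(OCc3ccccc3)c(OC)c1)C2c1cc(OCc3ccccc3)cc(OCc3ccccc3)c1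
F4 | step 2 | ethyl 4-{[4-(benzyloxy)-3-methoxyphenyl](4-methylbenzenesulfonyl)methyl}-3-hydroxy-5-oxocyclohex-3-ene-1-carboxylate | CCOC(=O)C1CC(=O)C(C(c2ccc(OCc3ccccc3)c(OC)c2)S(=O)(=O)c2ccc(C)cc2)=C(O)C1
F0 | step 5 | none | none
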